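**Retrosynthetic overview**

- The target is traced back through its 7-O-silyl flavanone and the (2S)-flavan-4-ol to a 2,4-cis-4-methoxyflavan; the C4 carbonyl passes through the key step as a methoxy-bearing carbon.
- The strategy rests on ring C (O1–C2–C3–C4–C4a–C8a): the bonds O1–C2 and C3–C4 lie on either side of the C2–C3 unit, which is the vinyl group of a ring B styrene. O1, C8a, C4a and C4 are the phenol oxygen, two ring A carbons and the formyl carbon of a salicylaldehyde. Both bonds are cut at once, as a retro oxa-[4+2] of a methoxy ortho-quinone methide.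
- Ring A partner: 2-hydroxy-3-prenyl-4-(triisopropylsilyloxy)benzaldehyde, from 2,4-dihydroxybenzaldehyde by O4 1,1-dimethylpropargylation, semihydrogenation, aromatic Claisen shift to C3 and O4 silylation. Ring B partner: 2,2-dimethyl-6-vinylchroman, by Wittig methylenation of the chroman aldehyde.
- Ring order: ring A and the chroman (ring B with its dimethylpyran ring) are bought in; ring C is the only ring made, in the cycloaddition, which also sets C2 as S.

Key step: step 6

Assumption: 2,2-dimethylchroman-6-carbaldehyde is a catalogue compound and is used as bought.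

**Route**

Step 1
Reactants: 1 2,4-dihydroxybenzaldehyde; 2 3-chloro-3-methylbut-1-yne
Product: 3 2-hydroxy-4-[(2-methylbut-3-yn-2-yl)oxy]benzaldehyde
Conditions: K2CO3, KI, CuI (cat.), acetone, reflux
Reagents that add atoms: none
Why: Copper-catalysed propargylic etherification (a Williamson-type O-alkylation through the copper acetylide) should take place at the 4-OH, the more acidic phenol, because the 2-OH is tied up in a hydrogen bond to the formyl group.

Step 2
Reactants: 3 2-hydroxy-4-[(2-methylbut-3-yn-2-yl)oxy]benzaldehyde
Product: 4 2-hydroxy-4-[(2-methylbut-3-en-2-yl)oxy]benzaldehyde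
Conditions: H2 (1 atm), Pd/CaCO3 poisoned with Pb(OAc)2 (Lindlar catalyst), quinoline, EtOAc, rt
Reagents that add atoms: none
Why: Lindlar semihydrogenation should stop at the terminal alkene and leave the aldehyde and the aryl ether untouched; the product is kept at or below room temperature because the 1,1-dimethylallyl ether rearranges easily.

Step 3
Reactants: 4 2-hydroxy-4-[(2-methylbut-3-en-2-yl)oxy]benzaldehyde
Product: 5 2,4-dihydroxy-3-(3-methylbut-2-en-1-yl)benzaldehyde
Conditions: PhNEt2, 150 °C
Reagents that add atoms: none
Why: The aromatic Claisen rearrangement, a [3,3]-sigmatropic shift with allyl inversion that turns the 1,1-dimethylallyl ether into a C-prenyl group, should go to C3 because the chelated 2-hydroxy aldehyde fixes the higher double-bond character in the C3–C4 bond, and tautomerisation then restores the resorcinol.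

Step 4
Reactants: 5 2,4-dihydroxy-3-(3-methylbut-2-en-1-yl)benzaldehyde
Product: 6 2-hydroxy-3-prenyl-4-(triisopropylsilyloxy)benzaldehyde
Conditions: TIPSCl, imidazole, DMF, 0 °C → rt
Reagents that add atoms: triisopropylsilyl chloride, CC(C)[Si](Cl)(C(C)C)C(C)C
Why: Selective O-silylation should occur at the 4-OH, since the 2-OH is deactivated by its hydrogen bond to the aldehyde and stays free for the key step, and the bulky aryl silyl ether tolerates the acids of steps 6 and 7.

Step 5
Reactants: 7 2,2-dimethylchroman-6-carbaldehyde
Product: 8 2,2-dimethyl-6-vinylchroman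
Conditions: Ph3PCH3Br, KOtBu, THF, 0 °C → rt
Reagents that add atoms: methyltriphenylphosphonium bromide, C[P+](c1ccccc1)(c1ccccc1)c1ccccc1.[Br-]
Why: Wittig methylenation of an aromatic aldehyde with the non-stabilised ylide should give the terminal styrene, with the chroman ether inert to the base.

Step 6
Reactants: 6 2-hydroxy-3-prenyl-4-(triisopropylsilyloxy)benzaldehyde; 8 2,2-dimethyl-6-vinylchroman; 9 trimethyl orthoformate
Product: 12 (2S,4S)-2-(2,2-dimethylchroman-6-yl)-4-methoxy-8-prenyl-7-(triisopropylsilyloxy)chroman (2,4-cis), via dimethyl acetal 10 (not isolated), via methoxy ortho-quinone methide 11 (not isolated)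
Conditions: 6, 9, 3,3'-bis(2,4,6-triisopropylphenyl)-1,1'-binaphthyl-2,2'-diyl hydrogen phosphate (10 mol %, one enantiomer, chosen for the 2S configuration), toluene, rt; then 8 (excess), 0 °C → rt
Reagents that add atoms: none
Why: Proposed new method: the phosphoric acid should first catalyse acetal formation with the orthoformate to give 10, then protonate it and expel methanol to give the E-configured methoxy ortho-quinone methide 11, held as a hydrogen-bonded ion pair with the chiral phosphate; the CH2 terminus of styrene 8 attacks the methide carbon (C3–C4) and the ring A oxygen collapses on the developing para-alkoxybenzylic centre (O1–C2) in an asynchronous inverse-electron-demand oxa-[4+2] cycloaddition. The closest known reactions are the achiral acid-catalysed three-component condensation of salicylaldehydes, trimethyl orthoformate and styrenes to 2,4-cis-4-methoxyflavans and the chiral phosphoric acid catalysed [4+2] additions of ortho-quinone methides made from ortho-hydroxybenzyl alcohols; their combination, with an acetal-derived methide and a styrene that offers no hydrogen bond to the catalyst, has not been shown. Ring C, the only ring formed, is closed by the intermolecular [4+2] addition itself, four atoms (O1, C8a, C4a, C4) coming from the methide and two (C2, C3) from the styrene. C2 should be set as S by the face of the methide that the 2,4,6-triisopropylphenyl groups of the phosphate leave open (whichever antipode of the acid delivers this sense is taken), and C4 follows from the E methide and an endo aryl group, which gives the 2,4-cis isomer; C4 is erased later, so either C4 epimer of a 2S product is usable. The step needs regioselectivity, secured by the polarity of the para-alkoxystyrene (nucleophilic CH2 end, cation-stabilising ring B), and chemoselectivity for the styrene over the prenyl alkene and against addition of the free 2-OH to the prenyl group, secured by the higher nucleophilicity of the styrene and by the weak acidity of the phosphoric acid.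

Step 7
Reactants: 12 (2S,4S)-2-(2,2-dimethylchroman-6-yl)-4-methoxy-8-prenyl-7-(triisopropylsilyloxy)chroman
Product: 13 (2S)-2-(2,2-dimethylchroman-6-yl)-8-prenyl-7-(triisopropylsilyloxy)chroman-4-ol (C4 epimer mixture)
Conditions: TsOH·H2O (cat.), THF/H2O, rt
Reagents that add atoms: water, O
Why: Acid-catalysed SN1 solvolysis should exchange the methoxy group, because C4 is a benzylic ether activated by both the ortho ring oxygen O1 and the para silyloxy group and its cation is trapped by the large excess of water, whereas the less activated C2–O1 aryl benzyl ether is not ionised and C2 stays intact; the C4 epimer mixture is of no consequence.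

Step 8
Reactants: 13 (2S)-2-(2,2-dimethylchroman-6-yl)-8-prenyl-7-(triisopropylsilyloxy)chroman-4-ol
Product: 14 (2S)-2-(2,2-dimethylchroman-6-yl)-8-prenyl-7-(triisopropylsilyloxy)chroman-4-one
Conditions: Dess–Martin periodinane, pyridine, CH2Cl2, 0 °C → rt
Reagents that add atoms: none
Why: Dess–Martin oxidation of the secondary benzylic alcohol under pyridine buffering should converge both C4 epimers on the ketone without touching the prenyl alkene, the silyl ether or the C2 stereocentre.

Step 9
Reactants: 14 (2S)-2-(2,2-dimethylchroman-6-yl)-8-prenyl-7-(triisopropylsilyloxy)chroman-4-one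
Product: 15 euchrenone a17 [(2S)-2-(2,2-dimethylchroman-6-yl)-7-hydroxy-8-prenylchroman-4-one]
Conditions: TBAF, AcOH, THF, 0 °C
Reagents that add atoms: none
Why: Fluoride cleavage of the aryl silyl ether, buffered with acetic acid so that the medium does not become basic enough to open the flavanone to the chalcone, should release the 7-OH with C2 unchanged.

**Compound list**

1 | 2,4-dihydroxybenzaldehyde | O=Cc1ccc(O)cc1O | starting material
2 | 3-chloro-3-methylbut-1-yne | CC(C)(Cl)C#C | starting material
3 | 2-hydroxy-4-[(2-methylbut-3-yn-2-yl)oxy]benzaldehyde | C#CC(C)(C)Oc1ccc(C=O)c(O)c1 | intermediate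
4 | 2-hydroxy-4-[(2-methylbut-3-en-2-yl)oxy]benzaldehyde | C=CC(C)(C)Oc1ccc(C=O)c(O)c1 | intermediate
5 | 2,4-dihydroxy-3-(3-methylbut-2-en-1-yl)benzaldehyde | CC(C)=CCc1c(O)ccc(C=O)c1O | intermediate
6 | 2-hydroxy-3-prenyl-4-(triisopropylsilyloxy)benzaldehyde | CC(C)=CCc1c(O[Si](C(C)C)(C(C)C)C(C)C)ccc(C=O)c1O | intermediate
7 | 2,2-dimethylchroman-6-carbaldehyde | O=Cc1ccc2c(c1)CCC(C)(C)O2 | starting material
8 | 2,2-dimethyl-6-vinylchroman | C=Cc1ccc2c(c1)CCC(C)(C)O2 | intermediate
9 | trimethyl orthoformate | COC(OC)OC | starting material
10 | 6-(dimethoxymethyl)-2-prenyl-3-(triisopropylsilyloxy)phenol (formed in the flask) | CC(C)=CCc1c(O[Si](C(C)C)(C(C)C)C(C)C)ccc(C(OC)OC)c1O | intermediate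
11 | (6E)-6-(methoxymethylidene)-2-prenyl-3-(triisopropylsilyloxy)cyclohexa-2,4-dien-1-one (formed in the flask, bound to the phosphoric acid) | CC(C)=CCC1=C(O[Si](C(C)C)(C(C)C)C(C)C)C=C/C(=C\OC)C1=O | intermediate
12 | (2S,4S)-2-(2,2-dimethylchroman-6-yl)-4-methoxy-8-prenyl-7-(triisopropylsilyloxy)chroman (2,4-cis) | CC(C)=CCc1c(O[Si](C(C)C)(C(C)C)C(C)C)ccc2c1O[C@H](c1ccc3c(c1)CCC(C)(C)O3)C[C@@H]2OC | intermediate
13 | (2S)-2-(2,2-dimethylchroman-6-yl)-8-prenyl-7-(triisopropylsilyloxy)chroman-4-ol, C4 epimer mixture | CC(C)=CCc1c(O[Si](C(C)C)(C(C)C)C(C)C)ccc2c1O[C@H](c1ccc3c(c1)CCC(C)(C)O3)CC2O | intermediate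
14 | (2S)-2-(2,2-dimethylchroman-6-yl)-8-prenyl-7-(triisopropylsilyloxy)chroman-4-one | CC(C)=CCc1c(O[Si](C(C)C)(C(C)C)C(C)C)ccc2c1O[C@H](c1ccc3c(c1)CCC(C)(C)O3)CC2=O | intermediate
15 | euchrenone a17, (2S)-2-(2,2-dimethylchroman-6-yl)-7-hydroxy-8-prenylchroman-4-one | CC(C)=CCc1c(O)ccc2c1O[C@H](c1ccc3c(c1)CCC(C)(C)O3)CC2=O | target

**Step count**

Total steps: 9. Longest linear sequence: 8 (steps 1 to 4, then 6 to 9); step 5 is the one-step side branch.

**Steps most likely to fail, with fallbacks**

Step 6 (proposed new method). What may go wrong: poor facial discrimination when the styrene adds to the phosphate-bound methide, so that C2 is formed with low enantiomeric purity. The weak acid may also ionise the acetal too slowly, and acid-induced addition of the free 2-OH to the prenyl group may compete. The fallback uses known chemistry, sets out from 6, 8 and 9 and comes back at 14. The three components are combined under achiral Lewis acid catalysis (Sc(OTf)3, CH2Cl2, rt), the established racemic form of this condensation, which should give the racemic 2,4-cis-4-methoxyflavan F1 by way of 10 and 11. Hydrolysis under the conditions of step 7 should give the racemic flavan-4-ol F2, and Dess–Martin oxidation as in step 8 the racemic flavanone F3. F3 is then resolved kinetically by Noyori asymmetric transfer hydrogenation (RuCl[(R,R)-TsDPEN](p-cymene), HCO2H/Et3N, EtOAc, rt). This is expected to reduce the 2R ketone to the (2R,4R)-2,4-cis-flavan-4-ol F4 and to leave the 2S ketone, which after chromatography is 14. If the complex discriminates in the other sense, its (S,S) antipode is used.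

Step 7. What may go wrong: the C4 cation may lose a C3 proton (elimination to the flav-3-ene) instead of being trapped by water. Prolonged acid may also open the C2–O1 bond through the para-alkoxybenzylic cation and so erode the C2 configuration. The fallback sets out from 12 and comes back at 14, replacing solvolysis by oxidation. DDQ in CH2Cl2/H2O at 0 °C should abstract hydride from C4, the most hydridic C–H of the molecule (alpha to the methoxy group, on the ring with ortho and para oxygen donors). Water adds to the oxocarbenium ion and the hemiketal loses methanol, which should give ketone 14 directly, without acid and without 13. This is the known DDQ oxidation of electron-rich benzylic methyl ethers to carbonyl compounds. No new compound arises on the way (F0).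

Step 9. What may go wrong: basic fluoride or the phenoxide formed may trigger retro-oxa-Michael opening of the flavanone to the 2'-hydroxychalcone and reclosure, which would erode the configuration at C2. The fallback sets out from 13 and comes back at 15, changing the order of events so that the silyl group is removed before the ketone exists. TBAF (THF, 0 °C) on 13 should give the (2S)-flavan-4,7-diol F5, in which C2 is not activated by a carbonyl group. Chemoselective oxidation of its para-hydroxybenzylic alcohol with activated MnO2 (CH2Cl2, rt) should then give 15 under neutral conditions.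

**Further compounds**

F1 | step 6 | racemic 2,4-cis-2-(2,2-dimethylchroman-6-yl)-4-methoxy-8-prenyl-7-(triisopropylsilyloxy)chroman | CC(C)=CCc1c(O[Si](C(C)C)(C(C)C)C(C)C)ccc2c1OC(c1ccc3c(c1)CCC(C)(C)O3)CC2OC
F2 | step 6 | racemic 2-(2,2-dimethylchroman-6-yl)-8-prenyl-7-(triisopropylsilyloxy)chroman-4-ol, C4 epimer mixture | CC(C)=CCc1c(O[Si](C(C)C)(C(C)C)C(C)C)ccc2c1OC(c1ccc3c(c1)CCC(C)(C)O3)CC2O
F3 | step 6 | racemic 2-(2,2-dimethylchroman-6-yl)-8-prenyl-7-(triisopropylsilyloxy)chroman-4-one | CC(C)=CCc1c(O[Si](C(C)C)(C(C)C)C(C)C)ccc2c1OC(c1ccc3c(c1)CCC(C)(C)O3)CC2=O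
F4 | step 6 | (2R,4R)-2-(2,2-dimethylchroman-6-yl)-8-prenyl-7-(triisopropylsilyloxy)chroman-4-ol (2,4-cis) | CC(C)=CCc1c(O[Si](C(C)C)(C(C)C)C(C)C)ccc2c1O[C@@H](c1ccc3c(c1)CCC(C)(C)O3)C[C@H]2O
F0 | step 7 | none | none
F5 | step 9 | (2S)-2-(2,2-dimethylchroman-6-yl)-8-prenylchroman-4,7-diol, C4 epimer mixture | CC(C)=CCc1c(O)ccc2c1O[C@H](c1ccc3c(c1)CCC(C)(C)O3)CC2O
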